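**Retrosynthetic overview**
- The target comes from its methyl ether by O-demethylation. The diaryl ether C–O bond comes from metal-free aryl transfer from a diaryliodonium salt to 3,4,6-tribromo-2-methoxyphenol. Ring B is bought intact as 2,4-dibromo-1-iodobenzene.
- The tribromophenol comes from OH-directed ortho/para bromination of 3-bromo-2-methoxyphenol. Its bromine sits meta to OH and cannot be placed by aromatic substitution, so it is traced back to a carbonyl: 3-bromo-2-methoxycyclohex-2-enone, then 2-methoxycyclohexane-1,3-dione.
- The dione comes from decarboxylation and an intramolecular Claisen closure of an acyclic keto diester. That diester comes from the key intermolecular Michael C–C bond between methyl 4-methoxyacetoacetate and methyl acrylate.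
- Ring order: ring A is the only ring built (Michael, Claisen closure, aromatisation). Ring B is attached afterwards.

Assumption: the SMILES has no stereocentre and rotation about the ether bonds is fast, so the target is achiral and there is no enantiomer to select. The stereocentres in 3, 4, 5 and F2 are racemic and disappear on aromatisation.

**Step 1**
Reactants: 1 methyl 4-methoxyacetoacetate (methyl 4-methoxy-3-oxobutanoate, 1.2 equiv); 2 methyl acrylate
Product: 3 dimethyl 2-(methoxyacetyl)pentanedioate (racemic)
Conditions: NaOMe (10 mol%), MeOH, 0 °C to rt, 16 h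
Reagents that add atoms: none
Why: In this base-catalysed Michael addition, catalytic methoxide deprotonates only the doubly activated C2–H of 1, so the new C–C bond forms there and not at the methoxymethylene carbon, the slight excess of 1 suppresses double addition, and the new stereocentre is racemic and erased later.

**Step 2**
Reactants: 3 dimethyl 2-(methoxyacetyl)pentanedioate
Product: 4 methyl 3-methoxy-2,4-dioxocyclohexane-1-carboxylate (keto/enol and diastereomer mixture)
Conditions: NaOMe (2.0 equiv), MeOH, reflux, 8 h; then aq. HCl, 0 °C
Reagents that add atoms: none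
Why: In this intramolecular Claisen (Dieckmann-type) condensation the methoxy-bearing α-carbon of the ketone attacks the distal ester, which is the only closure giving an unstrained ring, and deprotonation of the acidic 1,3-dione drives the equilibrium as in the classical acetoacetate/crotonate route to dihydroresorcinols.

**Step 3**
Reactants: 4 methyl 3-methoxy-2,4-dioxocyclohexane-1-carboxylate
Product: 6 2-methoxycyclohexane-1,3-dione, via keto acid 5 (not isolated)
Conditions: 2 M NaOH (3 equiv), H2O, reflux, 4 h; then conc. HCl to pH 1, reflux, 1 h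
Reagents that add atoms: sodium hydroxide, [Na+].[OH-] (its oxygen sits only in 5 and leaves with the CO2)
Why: Saponification is followed by thermal decarboxylation of the β-keto acid, while the dione is protected as its enolate in base and the α-methoxy group is not acid-labile because its oxocarbenium ion would sit next to a carbonyl.

**Step 4**
Reactants: 6 2-methoxycyclohexane-1,3-dione
Product: 7 3-bromo-2-methoxycyclohex-2-en-1-one
Conditions: Ph3PBr2 (1.1 equiv), Et3N (1.1 equiv), CH2Cl2, 0 °C to rt, 3 h
Reagents that add atoms: triphenylphosphine dibromide, BrP(Br)(c1ccccc1)(c1ccccc1)c1ccccc1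
Why: In this Piers-type deoxybromination the enol oxygen becomes an oxyphosphonium leaving group that bromide replaces by addition–elimination, and the symmetrical dione can give only one bromo enone.

**Step 5**
Reactants: 7 3-bromo-2-methoxycyclohex-2-en-1-one
Product: 10 3-bromo-2-methoxyphenol, via silyl dienol ether 8 (not isolated), via aryl silyl ether 9 (not isolated)
Conditions: LiN(SiMe3)2 (1.1 equiv), Me3SiCl (1.3 equiv), THF, −78 to 0 °C, pentane filtration; DDQ (1.1 equiv), CH2Cl2, 0 °C to rt; 1 M HCl, THF, rt
Reagents that add atoms: chlorotrimethylsilane, C[Si](C)(C)Cl (the silyl group sits only in 8 and 9)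
Why: Kinetic enolisation and O-silylation give an electron-rich cyclohexa-1,3-diene that DDQ dehydrogenates to the arene by hydride abstraction and proton loss, either dienol ether regioisomer converges on the same arene, and the vinyl C–Br bond is untouched.

**Step 6**
Reactants: 10 3-bromo-2-methoxyphenol
Product: 11 3,4,6-tribromo-2-methoxyphenol
Conditions: Br2 (2.1 equiv), AcOH, 15 °C to rt, 2 h
Reagents that add atoms: bromine, BrBr
Why: In this electrophilic aromatic bromination the free OH directs to its para (C4) and ortho (C6) positions, while C5 is meta to OH and activated only by a doubly flanked, twisted methoxy group, so it stays unsubstituted.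

**Step 7**
Reactants: 12 2,4-dibromo-1-iodobenzene; 13 1,3,5-trimethoxybenzene
Product: 15 (2,4-dibromophenyl)(2,4,6-trimethoxyphenyl)iodonium tosylate, via hydroxy(tosyloxy)iodoarene 14 (not isolated)
Conditions: mCPBA (1.1 equiv), TsOH·H2O (1.05 equiv), MeCN, 77 °C, 1 h; then 13 (1.05 equiv), 77 °C, 10 min; Et2O precipitation
Reagents that add atoms: 4-toluenesulfonic acid monohydrate, Cc1ccc(cc1)S(=O)(=O)O.O; mCPBA, OOC(=O)c1cccc(Cl)c1 (its oxygen sits only in 14)
Why: One-pot oxidation of the aryl iodide to a Koser-type trivalent iodine reagent is followed by electrophilic aromatic substitution on the very electron-rich trimethoxybenzene, which gives the unsymmetrical diaryliodonium salt as a filterable solid.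

**Step 8**
Reactants: 11 3,4,6-tribromo-2-methoxyphenol; 15 (2,4-dibromophenyl)(2,4,6-trimethoxyphenyl)iodonium tosylate (1.2 equiv)
Product: 16 1,2,5-tribromo-4-(2,4-dibromophenoxy)-3-methoxybenzene
Conditions: K2CO3 (1.5 equiv), MeCN, 70 °C, 12 h, dark
Reagents that add atoms: none
Why: In this metal-free O-arylation by ligand exchange and ligand coupling at trivalent iodine, the electron-poor ortho-substituted 2,4-dibromophenyl group is transferred ipso while the trimethoxyphenyl group acts as a dummy ligand, and the absence of a transition metal keeps all C–Br bonds intact.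

**Step 9**
Reactants: 16 1,2,5-tribromo-4-(2,4-dibromophenoxy)-3-methoxybenzene
Product: 18 2,3,5-tribromo-6-(2,4-dibromophenoxy)phenol (target), via aryloxydibromoborane 17 (not isolated)
Conditions: BBr3 (2 equiv), CH2Cl2, −78 °C to rt, 12 h; then H2O, 0 °C
Reagents that add atoms: boron tribromide, BrB(Br)Br (boron and bromine sit only in 17)
Why: In this Lewis acid ether cleavage BBr3 binds the methoxy oxygen and bromide attacks the methyl carbon by SN2, whereas the diaryl ether has no sp3 carbon to attack and survives.

**Compound list**
1 | methyl 4-methoxy-3-oxobutanoate | COCC(=O)CC(=O)OC | starting material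
2 | methyl acrylate | C=CC(=O)OC | starting material
3 | dimethyl 2-(methoxyacetyl)pentanedioate (racemic) | COCC(=O)C(CCC(=O)OC)C(=O)OC | intermediate
4 | methyl 3-methoxy-2,4-dioxocyclohexane-1-carboxylate (stereoisomer mixture) | COC1C(=O)CCC(C(=O)OC)C1=O | intermediate
5 | 3-methoxy-2,4-dioxocyclohexane-1-carboxylic acid (not isolated) | COC1C(=O)CCC(C(=O)O)C1=O | intermediate
6 | 2-methoxycyclohexane-1,3-dione | COC1C(=O)CCCC1=O | intermediate
7 | 3-bromo-2-methoxycyclohex-2-en-1-one | COC1=C(Br)CCCC1=O | intermediate
8 | 1-bromo-2-methoxy-3-(trimethylsilyloxy)cyclohexa-1,3-diene (not isolated) | COC1=C(Br)CCC=C1O[Si](C)(C)C | intermediate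
9 | (3-bromo-2-methoxyphenoxy)trimethylsilane (not isolated) | COc1c(Br)cccc1O[Si](C)(C)C | intermediate
10 | 3-bromo-2-methoxyphenol | COc1c(O)cccc1Br | intermediate
11 | 3,4,6-tribromo-2-methoxyphenol | COc1c(O)c(Br)cc(Br)c1Br | intermediate
12 | 2,4-dibromo-1-iodobenzene | Ic1ccc(Br)cc1Br | starting material
13 | 1,3,5-trimethoxybenzene | COc1cc(OC)cc(OC)c1 | starting material
14 | 2,4-dibromo-1-[hydroxy(tosyloxy)iodo]benzene (not isolated) | Cc1ccc(cc1)S(=O)(=O)OI(O)c1ccc(Br)cc1Br | intermediate
15 | (2,4-dibromophenyl)(2,4,6-trimethoxyphenyl)iodonium tosylate | COc1cc(OC)c([I+]c2ccc(Br)cc2Br)c(OC)c1.Cc1ccc(cc1)S(=O)(=O)[O-] | intermediate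
16 | 1,2,5-tribromo-4-(2,4-dibromophenoxy)-3-methoxybenzene | COc1c(Br)c(Br)cc(Br)c1Oc1ccc(Br)cc1Br | intermediate
17 | dibromo[2,3,5-tribromo-6-(2,4-dibromophenoxy)phenoxy]borane (not isolated) | BrB(Br)Oc1c(Br)c(Br)cc(Br)c1Oc1ccc(Br)cc1Br | intermediate
18 | 2,3,5-tribromo-6-(2,4-dibromophenoxy)phenol | Oc1c(Br)c(Br)cc(Br)c1Oc1ccc(Br)cc1Br | target

Total step count: 9. Longest linear sequence: 8 (steps 1–6, 8, 9). Step 7 is a one-step side branch.

**Steps most likely to fail**

Step 2 (Claisen closure). The acidic β-keto ester C–H of 3 may consume the base, or retro-Claisen and retro-Michael cleavage may compete with ring closure. The fallback sets out from 3 and removes the activating ester first. Krapcho dealkoxycarbonylation (LiCl, wet DMSO, 150 °C) touches only the geminally activated ester and gives methyl 6-methoxy-5-oxohexanoate F1. This simple δ-keto ester is closed with KOt-Bu in THF (0 °C to rt, acid quench), where only the six-membered closure is possible. The fallback bypasses 4 and 5 and comes back at 6.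

Step 5 (aromatisation). Enolisation of the β-bromo enone or the DDQ oxidation may be unclean. The fallback sets out from 7 and uses halogenation and elimination instead of dehydrogenation. CuBr2 (2.2 equiv) in refluxing EtOAc/CHCl3 gives 3,6-dibromo-2-methoxycyclohex-2-en-1-one F2. Li2CO3/LiBr in DMF at 110 °C then causes dehydrobromination and tautomerisation, and the fallback comes back at 10. Stray bromination can only land on C4 or C6, the two positions that step 6 brominates anyway.

Step 8 (O-arylation). The hindered, weakly nucleophilic phenoxide may couple sluggishly. The fallback sets out from 11 and builds the ether by SNAr: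
- Reaction with 2-bromo-1-fluoro-4-nitrobenzene (K2CO3, DMF, 80 °C) gives 1,2,5-tribromo-4-(2-bromo-4-nitrophenoxy)-3-methoxybenzene F3.
- Fe powder/NH4Cl (EtOH–H2O, 80 °C) reduces the nitro group without debromination to 3-bromo-4-(3,4,6-tribromo-2-methoxyphenoxy)aniline F4.
- NaNO2 in aq. HBr/AcOH at 0 °C gives 3-bromo-4-(3,4,6-tribromo-2-methoxyphenoxy)benzenediazonium bromide F5.
- CuBr/HBr (0 to 60 °C, Sandmeyer) converts F5 into the aryl bromide, and the fallback comes back at 16.

**Further compounds**
F1 | step 2 | methyl 6-methoxy-5-oxohexanoate | COCC(=O)CCCC(=O)OC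
F2 | step 5 | 3,6-dibromo-2-methoxycyclohex-2-en-1-one (racemic) | COC1=C(Br)CCC(Br)C1=O
F3 | step 8 | 1,2,5-tribromo-4-(2-bromo-4-nitrophenoxy)-3-methoxybenzene | COc1c(Br)c(Br)cc(Br)c1Oc1ccc(cc1Br)[N+](=O)[O-]
F4 | step 8 | 3-bromo-4-(3,4,6-tribromo-2-methoxyphenoxy)aniline | COc1c(Br)c(Br)cc(Br)c1Oc1ccc(N)cc1Br
F5 | step 8 | 3-bromo-4-(3,4,6-tribromo-2-methoxyphenoxy)benzenediazonium bromide | COc1c(Br)c(Br)cc(Br)c1Oc1ccc(cc1Br)[N+]#N.[Br-]
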